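**Retrosynthetic overview**

- The target is a 2-methoxy-4-pyranone (O1, C2–OMe, C3–Et, C4=O, C5–Et, C6–side chain) with a (CH2)9CH(OAc)CH3 chain and one (S) carbinol; the acetate comes from a silyl ether and the C5 ethyl from a C5 iodide by Negishi coupling.
- Key disconnection O1–C6: C4(=O)–C5–C6 of the ring is an ynone and C2(OMe)–O1 is a methyl ester. A methyl 2-ethyl-3-oxohexadec-4-ynoate therefore closes by iodonium-induced 6-endo-dig attack of the ester carbonyl oxygen on C6, which leaves iodine on C5.
- The ketoester comes from aldol addition of the methyl butanoate lithium enolate to a fourteen-carbon ynal, then oxidation; the ynal comes from formylation of a silylated terminal alkyne.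
- The terminal alkynol comes from an alkyne zipper on the adduct of dec-1-ynyllithium and (S)-propylene oxide, which supplies the only stereocenter from the chiral pool.
- Ring order: there is one ring, the pyranone, and it is closed in step 7, after all chain carbons except the C5 ethyl are in place.

Key step: step 7

Remark: the ester α-carbon of the acyclic ester intermediates, and the carbinol carbon of the aldol adduct, are formed without control and are drawn without configuration, because both become sp2 ring carbons in the key step. TBS = tert-butyldimethylsilyl; NIS = N-iodosuccinimide.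

**Route**

Step 1
Reactants: 1 dec-1-yne; 2 (S)-propylene oxide [(S)-2-methyloxirane]
Product: 4 (S)-tridec-4-yn-2-ol, via dec-1-ynyllithium 3 (not isolated)
Conditions: 1, n-BuLi, THF, −78 °C; BF3·OEt2; then 2, −78 °C; H2O quench
Reagents that add atoms: none
Why: BF3-promoted SN2 opening of a terminal epoxide by an alkynyllithium takes place at the unsubstituted CH2, so no bond to the stereocenter is broken and the (S) configuration of 2 is carried into 4.

Step 2
Reactants: 4 (S)-tridec-4-yn-2-ol
Product: 5 (S)-tridec-12-yn-2-ol
Conditions: KH, H2N(CH2)3NH2, rt (forms KNH(CH2)3NH2); then 4, 0 °C → rt; ice-water quench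
Reagents that add atoms: none
Why: In the alkyne zipper isomerisation the amide base moves the triple bond along the chain through allene intermediates until it is trapped as the terminal acetylide, while the carbinol carbon, held as its potassium alkoxide, has no acidic hydrogen and keeps its configuration.

Step 3
Reactants: 5 (S)-tridec-12-yn-2-ol
Product: 6 (S)-tert-butyldimethyl(tridec-12-yn-2-yloxy)silane
Conditions: TBSCl, imidazole, DMF, rt
Reagents that add atoms: tert-butyldimethylsilyl chloride, CC(C)(C)[Si](C)(C)Cl
Why: Imidazole-mediated O-silylation of a secondary alcohol is routine and gives an ether that withstands the organolithium, enolate, oxidation and coupling steps that follow.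

Step 4
Reactants: 6 (S)-tert-butyldimethyl(tridec-12-yn-2-yloxy)silane
Product: 8 (S)-13-(tert-butyldimethylsilyloxy)tetradec-2-ynal, via lithium acetylide 7 (not isolated)
Conditions: n-BuLi, THF, −78 °C; DMF, −78 °C → rt; reverse quench into cold aq. KH2PO4
Reagents that add atoms: N,N-dimethylformamide, CN(C)C=O
Why: Formylation of a lithium acetylide with DMF gives a stable hemiaminal alkoxide that releases the ynal only on the buffered acidic quench, which keeps the liberated dimethylamine protonated and so prevents its conjugate addition.

Step 5
Reactants: 9 methyl butanoate; 8 (S)-13-(tert-butyldimethylsilyloxy)tetradec-2-ynal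
Product: 11 methyl (15S)-15-(tert-butyldimethylsilyloxy)-2-ethyl-3-hydroxyhexadec-4-ynoate (mixture of C2/C3 diastereomers), via lithium enolate of methyl butanoate 10 (not isolated)
Conditions: 9, LiN(i-Pr)2 (LDA), THF, −78 °C; then 8, −78 °C; AcOH quench at −78 °C
Reagents that add atoms: none
Why: Aldol addition of a preformed ester lithium enolate to an ynal is a fast 1,2-addition at −78 °C, and the two new centers need no control because both are removed later.

Step 6
Reactants: 11 methyl (15S)-15-(tert-butyldimethylsilyloxy)-2-ethyl-3-hydroxyhexadec-4-ynoate
Product: 12 methyl (15S)-15-(tert-butyldimethylsilyloxy)-2-ethyl-3-oxohexadec-4-ynoate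
Conditions: Dess–Martin periodinane (1.2 equiv), CH2Cl2, 0 °C → rt; used promptly
Reagents that add atoms: none
Why: Dess–Martin oxidation converts the propargylic β-hydroxy ester into the ynone β-ketoester under near-neutral conditions that leave the silyl ether and the triple bond intact.

Step 7
Reactants: 12 methyl (15S)-15-(tert-butyldimethylsilyloxy)-2-ethyl-3-oxohexadec-4-ynoate
Product: 13 (S)-6-[10-(tert-butyldimethylsilyloxy)undecyl]-3-ethyl-5-iodo-2-methoxy-4H-pyran-4-one
Conditions: NIS (1.2 equiv), AgN(SO2CF3)2 (10 mol %), CH2Cl2, 0 °C → rt, dark
Reagents that add atoms: N-iodosuccinimide, O=C1CCC(=O)N1I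
Why: Proposed new method: the silver-activated N–I reagent transfers I+ to the ynone triple bond while the carbonyl oxygen of the methyl ester, five atoms away in the keto tautomer, adds to the alkyne carbon remote from the ketone, so that O1–C6 and C5–I form in one anti addition and the ring closes in the 6-endo-dig mode; the cyclic dialkoxycarbenium ion then gives up the proton on the ethyl-bearing C3 to succinimide anion and the neutral 2-methoxy-4-pyranone results. The closest known reactions are the ICl cyclisation of 2-methoxyaryl alkynyl ketones to 3-iodochromones, the iodolactonisation of alkynyl esters through the ester carbonyl oxygen, and the gold-catalysed 6-endo cycloisomerisation of 3-oxoalk-4-ynoates to 2-alkoxy-4-pyranones; what is new is an ester carbonyl oxygen closing onto an iodonium-activated ynone with loss of a proton in place of the O-alkyl group. The step needs attack at C6 (6-endo) and not at C5 (5-exo), and the ynone polarisation secures this, because C6 is the electron-poor β-carbon and C5 the carbon that accepts the electrophile. It also needs the O-methyl group to stay, which the halide-free iodine source and the very acidic C3–H secure, since deprotonation outruns any SN2 demethylation. Iodination at the enolisable C3 is the competing process; the tertiary α-iodo ketoester so formed is itself an I+ donor and cannot aromatise, whereas ring closure is irreversible, and a pyranone formed by silver-catalysed cycloisomerisation without iodine would be iodinated at its nucleophilic C5 under the same conditions. No stereocenter is formed, the epimeric α-carbon of 12 becomes sp2, and the remote silyloxy carbinol center is not involved.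

Step 8
Reactants: 13 (S)-6-[10-(tert-butyldimethylsilyloxy)undecyl]-3-ethyl-5-iodo-2-methoxy-4H-pyran-4-one
Product: 14 (S)-6-[10-(tert-butyldimethylsilyloxy)undecyl]-3,5-diethyl-2-methoxy-4H-pyran-4-one
Conditions: EtZnBr (2 equiv, THF solution), PdCl2(dppf) (5 mol %; dppf = 1,1'-bis(diphenylphosphino)ferrocene), THF, 50 °C
Reagents that add atoms: ethylzinc bromide, CC[Zn]Br
Why: Negishi coupling of the α-iodoenone-type C5–I bond with a primary alkylzinc is favoured by fast oxidative addition and by the wide-bite-angle diphosphine, which speeds reductive elimination relative to β-hydride elimination, and the mild zinc reagent leaves the methoxy group and the silyl ether alone.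

Step 9
Reactants: 14 (S)-6-[10-(tert-butyldimethylsilyloxy)undecyl]-3,5-diethyl-2-methoxy-4H-pyran-4-one
Product: 15 (S)-3,5-diethyl-6-(10-hydroxyundecyl)-2-methoxy-4H-pyran-4-one
Conditions: HF·pyridine, pyridine, THF, 0 °C → rt
Reagents that add atoms: none
Why: Fluoride-driven desilylation breaks only the O–Si bond, so the carbinol configuration is retained, and the pyridine buffer protects the acid-sensitive 2-methoxy-4-pyranone.

Step 10
Reactants: 15 (S)-3,5-diethyl-6-(10-hydroxyundecyl)-2-methoxy-4H-pyran-4-one
Product: 16 (S)-11-(3,5-diethyl-6-methoxy-4-oxo-4H-pyran-2-yl)undecan-2-yl acetate (CNP0203650.1)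
Conditions: Ac2O, pyridine, DMAP (cat.), CH2Cl2, rt
Reagents that add atoms: acetic anhydride, CC(=O)OC(C)=O
Why: DMAP-catalysed O-acylation of the secondary alcohol takes place at oxygen with retention of the (S) configuration and gives the target.

**Compound list**

1 | dec-1-yne | C#CCCCCCCCC | starting material
2 | (S)-propylene oxide | C[C@H]1CO1 | starting material
3 | dec-1-ynyllithium | [Li]C#CCCCCCCCC | intermediate
4 | (S)-tridec-4-yn-2-ol | CCCCCCCCC#CC[C@H](C)O | intermediate
5 | (S)-tridec-12-yn-2-ol | C#CCCCCCCCCC[C@H](C)O | intermediate
6 | (S)-tert-butyldimethyl(tridec-12-yn-2-yloxy)silane | C#CCCCCCCCCC[C@H](C)O[Si](C)(C)C(C)(C)C | intermediate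
7 | lithium acetylide of 6 | [Li]C#CCCCCCCCCC[C@H](C)O[Si](C)(C)C(C)(C)C | intermediate
8 | (S)-13-(tert-butyldimethylsilyloxy)tetradec-2-ynal | O=CC#CCCCCCCCCC[C@H](C)O[Si](C)(C)C(C)(C)C | intermediate
9 | methyl butanoate | CCCC(=O)OC | starting material
10 | lithium enolate of methyl butanoate (geometry not relevant) | CCC=C(O[Li])OC | intermediate
11 | methyl (15S)-15-(tert-butyldimethylsilyloxy)-2-ethyl-3-hydroxyhexadec-4-ynoate (C2/C3 mixture) | COC(=O)C(CC)C(O)C#CCCCCCCCCC[C@H](C)O[Si](C)(C)C(C)(C)C | intermediate
12 | methyl (15S)-15-(tert-butyldimethylsilyloxy)-2-ethyl-3-oxohexadec-4-ynoate (C2 epimers) | COC(=O)C(CC)C(=O)C#CCCCCCCCCC[C@H](C)O[Si](C)(C)C(C)(C)C | intermediate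
13 | (S)-6-[10-(tert-butyldimethylsilyloxy)undecyl]-3-ethyl-5-iodo-2-methoxy-4H-pyran-4-one | CCc1c(OC)oc(CCCCCCCCC[C@H](C)O[Si](C)(C)C(C)(C)C)c(I)c1=O | intermediate
14 | (S)-6-[10-(tert-butyldimethylsilyloxy)undecyl]-3,5-diethyl-2-methoxy-4H-pyran-4-one | CCc1c(OC)oc(CCCCCCCCC[C@H](C)O[Si](C)(C)C(C)(C)C)c(CC)c1=O | intermediate
15 | (S)-3,5-diethyl-6-(10-hydroxyundecyl)-2-methoxy-4H-pyran-4-one | CCc1c(OC)oc(CCCCCCCCC[C@H](C)O)c(CC)c1=O | intermediate
16 | (S)-11-(3,5-diethyl-6-methoxy-4-oxo-4H-pyran-2-yl)undecan-2-yl acetate | CCc1c(CCCCCCCCC[C@H](C)OC(C)=O)oc(OC)c(CC)c1=O | target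

**Step count and risks**

Total step count: 10. Longest linear sequence: 10 steps, from 1 and 2 to 16; methyl butanoate 9 enters at step 5.

Steps most likely to fail:

1. Step 7 (iodocyclisation). Activation of the electron-poor triple bond may be too slow, so that iodination at the enol carbon C3 or decomposition of the ynone takes over, or the methyl group may be lost after ring closure. The fallback separates ring closure from iodination and uses known chemistry. Setting out from 12, gold-catalysed 6-endo cycloisomerisation of the 3-oxoalk-4-ynoate with Ph3PAuN(SO2CF3)2 (5 mol %) in CH2Cl2 at rt should give (S)-6-[10-(tert-butyldimethylsilyloxy)undecyl]-3-ethyl-2-methoxy-4H-pyran-4-one F1. Electrophilic iodination of its only free ring position, the nucleophilic C5, with NIS and catalytic CF3CO2H in MeCN then returns to the route at 13.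

2. Step 8 (Negishi coupling). β-Hydride elimination from the ethylpalladium intermediate with reductive loss of iodine, or slow transmetalation at the hindered C5, may erode the coupling. The fallback replaces the sp3 partner by an sp2 partner that has no β-hydride pathway. Setting out from 13, Stille coupling with tributyl(vinyl)stannane (Pd(PPh3)4, CuI, DMF, 60 °C) should give (S)-6-[10-(tert-butyldimethylsilyloxy)undecyl]-5-ethenyl-3-ethyl-2-methoxy-4H-pyran-4-one F2. Selective hydrogenation of the vinyl group (H2, RhCl(PPh3)3, benzene/ethanol, rt) then returns to the route at 14.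

3. Step 6 (oxidation to the ynone ketoester). Further oxidation at the doubly activated α-carbon by excess periodinane, or premature cyclisation and decomposition of the sensitive ketoester during isolation, may lower the return. The fallback reaches the ketone oxidation level by acylation, with no oxidant. Setting out from 6, lithiation to 7 and trapping with N-methoxy-N-methylcarbamoyl chloride (THF, −78 °C → 0 °C) should give (S)-13-(tert-butyldimethylsilyloxy)-N-methoxy-N-methyltetradec-2-ynamide F3. Acylation of the enolate 10 (from 9 and LDA, THF, −78 °C) with this amide, with a cold AcOH quench so that the released amine cannot add to the ynone, returns to the route at 12.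

**Further compounds**

F1 | step 7 | (S)-6-[10-(tert-butyldimethylsilyloxy)undecyl]-3-ethyl-2-methoxy-4H-pyran-4-one | CCc1c(OC)oc(CCCCCCCCC[C@H](C)O[Si](C)(C)C(C)(C)C)cc1=O
F2 | step 8 | (S)-6-[10-(tert-butyldimethylsilyloxy)undecyl]-5-ethenyl-3-ethyl-2-methoxy-4H-pyran-4-one | CCc1c(OC)oc(CCCCCCCCC[C@H](C)O[Si](C)(C)C(C)(C)C)c(C=C)c1=O
F3 | step 6 | (S)-13-(tert-butyldimethylsilyloxy)-N-methoxy-N-methyltetradec-2-ynamide | CON(C)C(=O)C#CCCCCCCCCC[C@H](C)O[Si](C)(C)C(C)(C)C
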